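Two routes turn E and G into E.G, and the comparison to hold on to is between their rates: the plain step, E + G giving E.G, and the assisted step, where E.G itself is the autocatalyst.

| setting | south-east | south | north-east |
|---|---|---|---|
| J | 5.0 mM | 10 mM | 20 mM |
| G | 1.00 equiv | 1.00 equiv | 1.00 equiv |
| time | 30 min | 30 min | 30 min |

    E + G + E.G → 2 E.G (k1 = 3820 M⁻² min⁻¹)
    G → Z (k2 = 6.06 × 10⁻⁵ min⁻¹)
    J ⇌ E, rate k3*(cs3 - [E]) while solid is left; crystals form when [E] > cs3 (cs3 = 7.7 mM, k3 = 0.0102 min⁻¹)
    E + G → E.G (k4 = 0.146 M⁻¹ min⁻¹)

- as a solid, counted per litre of solution: J
- at the start none of J is in solution
- "hardly changes" means that all values lie within two and a half points (for a concentration: within two and a half percent of the largest)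
- run time (south-east): 30 min

- [E.G] at the end for south-east, south, north-east, in this order
- the course of these numbers from the first flask to the last (falls, then rises / hardly changes / rises all the way / rises, then falls / falls all the way)

1. First instants. E.G is absent and no J is in solution, so dissolving must come first. Its rate law starts at 0.0785 mM min⁻¹ and has no charge in it.

2. Middle. E climbs towards its solubility and, with nothing taken out, reaches 2.03 mM at 30 min. That is less than the solubility and less than the 5.0 mM of south-east, the lowest charge, so solid stays. In south-east the plain step alone gives E a pseudo-first-order half-life of 16 h, far longer than the run, so E simply accumulates. The area under its curve is 1.92 M·s.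

3. What is about to matter. E and G cancel between the two rates, so assisted over plain is [E.G] divided by the takeover level, the [E.G] at which both routes run equally fast, k4/k1 = 0.0382 mM.

4. Going round, south-east. Let u be k1 times the charge of G times the area, here 0.611. The first round, plain step alone, gives the level times u, 0.0234 mM. Putting that back adds half the square of u, giving 0.0305 mM. The rounds sum to level × (exp(u) − 1), which is 0.0322 mM.

5. The other flasks. South has u = 1.22, giving 0.0915 mM. North-east has u = 2.44, giving 0.402 mM. So my row rises all the way. I took no E out, and in north-east the reckoned product amounts to 19.8% of the E reckoned there, so I expect that figure to err on the high side.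

6. The forecast gives 0.032 mM, 0.089 mM and 0.33 mM, rises all the way, on the ground that product “grows autocatalytically at a rate proportional to G”; it stands below my figures for south and north-east.

7. The flask gives 0.0317 mM, 0.0876 mM and 0.333 mM, rises all the way.

In south-east at 30.0 min, the assisted step gives E a half-life of 19 h against 16 h by the plain step, so it is still the slower, and 0.0317 mM lies below the takeover level of 0.0382 mM. North-east has passed that level, standing at 8.72 times it, with E at 1.72 mM at 30.0 min.

All constants are those of an exercise; no experiment stands behind them.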